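**Retrosynthetic overview**

- The target is an unsymmetrical dibenzyl ether of two bromocatechols. With C1 as the ring carbon bearing CH2O, each ring has O4 para to C1 and O3 next to it (ring A: Br at C2 and C6; ring B: Br at C2, C5 and C6).
- Both C3–O bonds are cut last: double ortho-oxygenation of the bis-phenol (O4 only) to the bis(ortho-quinone), then reduction. This rests on ring A's phenol having C3–H and C5–H equivalent (mirror plane through C1 and C4) and ring B's phenol having C3–H as its only ring C–H.
- The bis-phenol comes from its diacetate, which is cut at one benzylic C–O bond into a 4-acetoxy-2,6-dibromobenzyl bromide and a 4-acetoxy-2,3,6-tribromobenzyl alcohol (silver-promoted etherification).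
- Both halves derive from 3,5-dibromo-4-methylphenol by acetylation and Wohl–Ziegler bromination; the ring B half is ortho-brominated first and its benzylic bromide is hydrolysed.
- No ring is formed: both arenes are carried intact from the cresol.

Key step: step 9

Remark: the target has no stereogenic element, so the "single enantiomer" requirement imposes no stereochemical task. Ring positions in the discussion are counted from C1 (the carbon bearing CH2O) towards the catechol oxygens (O3, O4).

**Route**

Step 1
Reactants: 1 3,5-dibromo-4-methylphenol; 2 acetic anhydride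
Product: 3 3,5-dibromo-4-methylphenyl acetate
Conditions: Ac2O (1.3 equiv), pyridine, DMAP (cat.), CH2Cl2, 0 °C → rt
Reagents that add atoms: acetic anhydride, CC(=O)OC(C)=O
Why: DMAP-catalysed O-acetylation of the phenol masks it as an ester that tolerates the radical bromination and keeps the ring from electrophilic bromination.

Step 2
Reactants: 3 3,5-dibromo-4-methylphenyl acetate; 4 N-bromosuccinimide
Product: 5 3,5-dibromo-4-(bromomethyl)phenyl acetate
Conditions: NBS (1.1 equiv), AIBN (5 mol %), PhCF3, 85 °C
Reagents that add atoms: N-bromosuccinimide, O=C1CCC(=O)N1Br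
Why: Wohl–Ziegler benzylic bromination at the only benzylic C–H bonds, with the two flanking bromines disfavouring a second bromination.

Step 3
Reactants: 1 3,5-dibromo-4-methylphenol; 4 N-bromosuccinimide
Product: 6 2,3,5-tribromo-4-methylphenol
Conditions: NBS (1.0 equiv, portionwise), p-TsOH·H2O (10 mol %), MeCN, 0 °C → rt, dark
Reagents that add atoms: N-bromosuccinimide, O=C1CCC(=O)N1Br
Why: Electrophilic aromatic bromination ortho to the phenol, where para is blocked by methyl, the two ortho positions are equivalent, and one equivalent of NBS plus deactivation by the new bromine should stop the reaction at the monobromide.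

Step 4
Reactants: 6 2,3,5-tribromo-4-methylphenol; 2 acetic anhydride
Product: 7 2,3,5-tribromo-4-methylphenyl acetate
Conditions: Ac2O (1.5 equiv), pyridine, DMAP (cat.), CH2Cl2, rt
Reagents that add atoms: acetic anhydride, CC(=O)OC(C)=O
Why: DMAP-catalysed O-acetylation, which should proceed on the acidic ortho-bromophenol despite the neighbouring bromine.

Step 5
Reactants: 7 2,3,5-tribromo-4-methylphenyl acetate; 4 N-bromosuccinimide
Product: 8 2,3,5-tribromo-4-(bromomethyl)phenyl acetate
Conditions: NBS (1.1 equiv), AIBN (5 mol %), PhCF3, 85 °C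
Reagents that add atoms: N-bromosuccinimide, O=C1CCC(=O)N1Br
Why: Wohl–Ziegler benzylic bromination, as in step 2, on a ring too electron-poor for nuclear bromination.

Step 6
Reactants: 8 2,3,5-tribromo-4-(bromomethyl)phenyl acetate
Product: 9 2,3,5-tribromo-4-(hydroxymethyl)phenyl acetate
Conditions: Ag2CO3 (1.0 equiv), acetone/H2O (4:1), rt → 40 °C, dark
Reagents that add atoms: water, O
Why: Silver-assisted solvolysis of the benzylic bromide, driven by precipitation of silver bromide, in a near-neutral carbonate-buffered medium chosen to spare the aryl acetate.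

Step 7
Reactants: 9 2,3,5-tribromo-4-(hydroxymethyl)phenyl acetate; 5 3,5-dibromo-4-(bromomethyl)phenyl acetate
Product: 10 4-{[(4-acetoxy-2,6-dibromobenzyl)oxy]methyl}-2,3,5-tribromophenyl acetate
Conditions: 5 (1.2 equiv), AgOTf (1.3 equiv), 2,6-di-tert-butyl-4-methylpyridine (1.5 equiv), 4 Å MS, CH2Cl2, −20 °C → rt, dark
Reagents that add atoms: none
Why: Silver triflate-promoted etherification, in which the benzyl triflate formed in situ alkylates the hindered alcohol while the hindered pyridine takes up the acid, so the aryl acetates are not transferred as they would be under Williamson base.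

Step 8
Reactants: 10 4-{[(4-acetoxy-2,6-dibromobenzyl)oxy]methyl}-2,3,5-tribromophenyl acetate
Product: 11 2,3,5-tribromo-4-{[(2,6-dibromo-4-hydroxybenzyl)oxy]methyl}phenol
Conditions: N2H4·H2O (3 equiv), THF, 0 °C; then aq. citric acid to pH 4
Reagents that add atoms: none
Why: Hydrazinolysis (nucleophilic acyl substitution) cleaves the activated aryl acetates at 0 °C, leaves the dibenzyl ether and aryl bromides untouched, and avoids the alcoholic solvent and heat that could solvolyse a para-hydroxybenzyl ether.

Step 9
Reactants: 11 2,3,5-tribromo-4-{[(2,6-dibromo-4-hydroxybenzyl)oxy]methyl}phenol; 12 2-iodoxybenzoic acid (IBX)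
Product: 14 3,4,6-tribromo-5-{[(2,6-dibromo-3,4-dihydroxybenzyl)oxy]methyl}benzene-1,2-diol, via bis(ortho-quinone) 13 (not isolated)
Conditions: IBX (2.6 equiv), DMF, rt → 40 °C, dark; then aq. Na2S2O4 (excess), 0 °C, work-up at pH 4
Reagents that add atoms: 2-iodoxybenzoic acid (IBX), O=C1OI(=O)(O)c2ccccc12
Why: Each phenol exchanges onto iodine(V) of IBX to give an aryloxy-λ5-iodane, the iodine-bound oxygen shifts within this complex to the neighbouring C3, and the iodine(III) catecholate then collapses to the ortho-quinone with loss of 2-iodobenzoic acid, so the C3–O bond of ring A and of ring B is made and 13 results; dithionite added to the same flask reduces both quinones to the catechols. This is the known IBX ortho-oxygenation of phenols to ortho-quinones with reductive work-up, run here at two phenols of one molecule. No ring is closed and no stereocentre is formed. The step needs ortho C–H oxygenation rather than ipso attack at C–Br or para attack: in ring A C3–H and C5–H are the same position by symmetry, in ring B C3–H is the only ring hydrogen, both para positions carry the benzylic carbon, and delivery from phenol-bound iodine keeps the oxygen ortho. The bromines lower the affinity of the phenols for iodine, so excess IBX and gentle warming are planned, and reduction as soon as 11 is consumed should keep the 4-alkyl ortho-quinones from tautomerising to quinone methides.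

**Compound list**

1 | 3,5-dibromo-4-methylphenol | Cc1c(Br)cc(O)cc1Br | starting material
2 | acetic anhydride | CC(=O)OC(C)=O | starting material
3 | 3,5-dibromo-4-methylphenyl acetate | CC(=O)Oc1cc(Br)c(C)c(Br)c1 | intermediate
4 | N-bromosuccinimide | O=C1CCC(=O)N1Br | starting material
5 | 3,5-dibromo-4-(bromomethyl)phenyl acetate | CC(=O)Oc1cc(Br)c(CBr)c(Br)c1 | intermediate
6 | 2,3,5-tribromo-4-methylphenol | Cc1c(Br)cc(O)c(Br)c1Br | intermediate
7 | 2,3,5-tribromo-4-methylphenyl acetate | CC(=O)Oc1cc(Br)c(C)c(Br)c1Br | intermediate
8 | 2,3,5-tribromo-4-(bromomethyl)phenyl acetate | CC(=O)Oc1cc(Br)c(CBr)c(Br)c1Br | intermediate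
9 | 2,3,5-tribromo-4-(hydroxymethyl)phenyl acetate | CC(=O)Oc1cc(Br)c(CO)c(Br)c1Br | intermediate
10 | 4-{[(4-acetoxy-2,6-dibromobenzyl)oxy]methyl}-2,3,5-tribromophenyl acetate | CC(=O)Oc1cc(Br)c(COCc2c(Br)cc(OC(C)=O)c(Br)c2Br)c(Br)c1 | intermediate
11 | 2,3,5-tribromo-4-{[(2,6-dibromo-4-hydroxybenzyl)oxy]methyl}phenol | Oc1cc(Br)c(COCc2c(Br)cc(O)c(Br)c2Br)c(Br)c1 | intermediate
12 | 2-iodoxybenzoic acid (IBX) | O=C1OI(=O)(O)c2ccccc12 | starting material
13 | 3,5-dibromo-4-{[(2,5,6-tribromo-3,4-dioxocyclohexa-1,5-dien-1-yl)methoxy]methyl}cyclohexa-3,5-diene-1,2-dione | O=C1C(=O)C=C(Br)C(COCC2=C(Br)C(=O)C(=O)C(Br)=C2Br)=C1Br | intermediate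
14 | 3,4,6-tribromo-5-{[(2,6-dibromo-3,4-dihydroxybenzyl)oxy]methyl}benzene-1,2-diol | Oc1cc(Br)c(COCc2c(Br)c(O)c(O)c(Br)c2Br)c(Br)c1O | target

**Step count**

Total step count: 9. Longest linear sequence: 7 steps (steps 3, 4, 5, 6, 7, 8, 9).

**Steps most likely to fail**

Step 9. Oxygen transfer to the two electron-poor bromophenols may be slow and stall after one ring, and the ortho-quinones may tautomerise to quinone methides or be attacked by water before they are reduced. The fallback sets out from 11 and comes back at 14. Magnesium-mediated ortho-formylation of both phenols (MgCl2, Et3N, paraformaldehyde, MeCN, reflux; Casiraghi–Skattebøl) should place a formyl group at C3 of each ring and give 2,4-dibromo-6-hydroxy-3-{[(2,3,6-tribromo-5-formyl-4-hydroxybenzyl)oxy]methyl}benzaldehyde F1. Dakin oxidation (H2O2, aq. NaOH, THF, 0 °C, under N2, acidic quench) then turns each ortho-hydroxy aldehyde, by way of its aryl formate, into the catechol and gives 14.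

Step 7. Alkylation between two di-ortho-brominated partners may be slow, so that the benzyl triflate is lost to adventitious water or benzyl groups exchange at the ether oxygen to give symmetrical ethers. The fallback sets out from 5 and 9 and comes back at 10. Oxidation of 5 with N-methylmorpholine N-oxide (MeCN, 4 Å MS, rt) gives 3,5-dibromo-4-formylphenyl acetate F2. Silylation of 9 (TMSCl, Et3N, CH2Cl2, 0 °C) gives 2,3,5-tribromo-4-[(trimethylsilyloxy)methyl]phenyl acetate F3. Reductive etherification of the two (Et3SiH, TMSOTf cat., CH2Cl2, −78 → 0 °C) forms the benzylic C–O bond by hydride capture of the oxocarbenium ion and gives 10.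

Step 6. The activated aryl acetate may be hydrolysed alongside the bromide, and ionisation at the hindered, electron-poor benzylic carbon may be slow. The fallback sets out from 8 and comes back at 9. Displacement with potassium acetate (KOAc, DMF, rt → 40 °C) gives 4-(acetoxymethyl)-2,3,5-tribromophenyl acetate F4. Methanolysis of both esters (K2CO3, MeOH, 0 °C) gives 2,3,5-tribromo-4-(hydroxymethyl)phenol F5. Selective acetylation of the phenoxide (Ac2O 1.05 equiv, aq. NaOH 1.0 equiv, 0 °C) in the presence of the hindered benzylic alcohol gives 9.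

**Further compounds**

F1 | step 9 | 2,4-dibromo-6-hydroxy-3-{[(2,3,6-tribromo-5-formyl-4-hydroxybenzyl)oxy]methyl}benzaldehyde | O=Cc1c(O)cc(Br)c(COCc2c(Br)c(C=O)c(O)c(Br)c2Br)c1Br
F2 | step 7 | 3,5-dibromo-4-formylphenyl acetate | CC(=O)Oc1cc(Br)c(C=O)c(Br)c1
F3 | step 7 | 2,3,5-tribromo-4-[(trimethylsilyloxy)methyl]phenyl acetate | CC(=O)Oc1cc(Br)c(CO[Si](C)(C)C)c(Br)c1Br
F4 | step 6 | 4-(acetoxymethyl)-2,3,5-tribromophenyl acetate | CC(=O)OCc1c(Br)cc(OC(C)=O)c(Br)c1Br
F5 | step 6 | 2,3,5-tribromo-4-(hydroxymethyl)phenol | OCc1c(Br)cc(O)c(Br)c1Br
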